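I asked how long each target stayed hot.

    starting material + free catalyst ⇌ catalyst intermediate A (K1 = 3.6 /M, k1 = 66 /M/s, Ea1 = 40.0 kJ/mol, ΔH1 = 2.00 kJ/mol)
    reagent + catalyst intermediate A ⇌ catalyst intermediate B (K2 = 150 /M, k2 = 0.52 /M/s, Ea2 = 61.0 kJ/mol, ΔH2 = −3.00 kJ/mol)
    catalyst intermediate B → free catalyst + target (k3 = 0.19 /s, Ea3 = 94.0 kJ/mol)
    reagent ⇌ dormant form (K4 = 0.26, k4 = 6.1 × 10⁻⁴ /s, Ea4 = 114 kJ/mol, ΔH4 = 30.0 kJ/mol)
    target → over-reaction product (k5 = 0.012 /s, Ea5 = 111 kJ/mol)
    (constants at 110 °C)

| setting | delta | alpha | gamma | zeta | beta |
|---|---|---|---|---|---|
| starting material | 0.20 M | 0.20 M (fed, over 80 s) | 0.20 M | 0.20 M | 0.20 M |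
| reagent | 0.240 M | 0.240 M | 0.240 M | 0.240 M (fed, over 8.0 s) | 0.240 M (fed, over 80 s) |
| free catalyst | 10 mM | 10 mM | 10 mM | 10 mM | 10 mM |
| time | 2.0 min | 2.0 min | 2.0 min | 2.0 min | 2.0 min |
| remark | everything together at the start at 90 °C, warmed to 110 °C at 80 s | all else is in the flask from the start; the feed brings no volume worth counting | everything together at the start | all else is in the flask from the start; the feed brings no volume worth counting | the addition at 90 °C, then warmed to 110 °C; the feed brings no volume worth counting |
| temperature |  | 110 °C | 110 °C | 110 °C |  |

* the flask that comes out highest in share of target in target plus over-reaction product, or "all alike" when all lie within 1.5 percentage points (delta / alpha / gamma / zeta / beta / all alike)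
* share of target in target plus over-reaction product at the end, delta
* share of target in target plus over-reaction product at the end, alpha
* share of target in target plus over-reaction product at the end, gamma
* share of target in target plus over-reaction product at the end, zeta
* share of target in target plus over-reaction product at the end, beta

- all constants are for 110 °C and move with temperature by the activation energies and enthalpies

- The first rung was binding: starting material and free catalyst relaxed to catalyst intermediate A in 0.0317 s, faster than the next rung, so in gamma I held that step at equilibrium, with intermediate A standing to free catalyst as 0.72.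
- Catalyst intermediate B filled next, in 3.14 s, and I reckoned its steady state at 0.645 of intermediate A, which put 21.3 % of the catalyst in B in gamma with the charges as they stood at the start.
- From that I reckoned gamma's making at 24.2 % of the charge over 2.0 min, and I took it as steady, dropping the fall in the charge as a correction.
- Slower again, target passed to over-reaction product with a lifetime of 83.3 s at 110 °C, and delta and beta spent 40.0 s there, giving 0.480 for the hot exposure, the time hot divided by that lifetime.
- Target made steadily through an exposure x keeps the share: one minus exp(−x), over x.
- Slower still, in gamma the loss of reagent to dormant form had a half-life of 19 min by its forward rate alone, against 2.0 min, so I dropped it from the reckoning.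
- Gamma, hot throughout, had exposure 1.44, which gave 53.0 %.
- In zeta and alpha I let the making lag by half the feed, which gave 54.0 % for zeta and 64.3 % for alpha.
- At 90 °C the rate constant of the release of target stood at 0.197 of its hot value and that of over-reaction at 0.147, so the constant of over-reaction fell by more than that of release.
- In delta, I reckoned cold-made target at 28.3 % of the making by that scaling and let it keep 57.7 %, with cold loss as the correction, and I let hot-made target keep 79.4 %, which gave 73.3 %.
- In beta, I assumed the cold making to be 0.5 of delta's, taking the mean reagent during the feed as 0.5 of its charge, so my weight for it was 16.5 %, which gave 75.8 %.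
- My highest flask was beta.
- The forecast put beta highest at 75 %, then delta 71.5 %, alpha 59 %, zeta 52.5 % and gamma 52 %, its alpha being lower than mine, on the ground that “the share depends mainly on how late the target forms and how long it spends hot”.
- The simulation put beta highest at 75.4 %, then delta 72.0 %, alpha 60.1 %, zeta 53.2 % and gamma 52.1 %.
- Beta spent 40.0 s hot against a target lifetime of 83.3 s, an exposure of 0.480, and held target 6.92 % and over-reaction product 2.26 % of the charge, while gamma, at exposure 1.44, held 10.3 % and 9.49 %. The same beta flask left until 3.0 min reached exposure 1.20, for which my rule gave 58.2 % for hot-made target alone, and the flask's share, with its cold-made target counted, read 54.1 %.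

(All constants are made up; no experiment stands behind them.)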